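**Retrosynthetic overview**
1. Target 31 ⇐ carbinol 28: global MOM removal, para-quinone methide formation and 5-exo intramolecular oxa-Michael (1,6-) addition close ring A last, trans to the fixed C3 centre.
2. 28 ⇐ ketone 27 (dynamic kinetic asymmetric hydrogenation sets C3 of ring A) ⇐ Pd α-arylation joining stilbene ketone 26 with ring-B aryl chloride 15.
3. 15 ⇐ carbinol 11 by the same quinone methide oxa-Michael closure (ring B first) ⇐ ketone 10 (dynamic kinetic hydrogenation) ⇐ two Pd α-arylations of acetophenone 6 with iodide 4 and bromide 9.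
4. 26 ⇐ acetophenone 25 + bromostilbene 23 (Pd α-arylation); 23 ⇐ Horner–Wadsworth–Emmons olefination of phosphonate 20 with aldehyde 22.
5. Ring order: dihydrobenzofuran ring B (step 8), then dihydrobenzofuran ring A (step 20).

Assumption: in both dynamic kinetic hydrogenations the Felkin–Anh ketone epimer (hydride anti to the 2,6-dioxygenated aryl) reduces faster, giving the like alcohols; if the unlike alcohol prevails, the antipodal catalyst is used so that the diarylmethine centre is as drawn.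

MOM = methoxymethyl.

**Route**

Step 1
Reactants: 1 5-chlorobenzene-1,3-diol
Product: 2 1-chloro-3,5-bis(methoxymethoxy)benzene
Conditions: MOMCl, K2CO3, acetone, 0 °C to rt
Reagents that add atoms: chloromethyl methyl ether, COCCl
Why: Williamson-type O-alkylation of both phenoxides installs acid-labile MOM ethers that direct the next metalation and survive base, palladium coupling and hydrogenation.

Step 2
Reactants: 2 1-chloro-3,5-bis(methoxymethoxy)benzene
Product: 4 5-chloro-2-iodo-1,3-bis(methoxymethoxy)benzene, via aryllithium 3 (not isolated)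
Conditions: n-BuLi, THF, 0 °C; then I2, −78 °C to rt
Reagents that add atoms: iodine, II
Why: Directed ortho-metalation, in which the two MOM ethers cooperatively steer n-BuLi to the carbon between them (the aryl chloride is not exchanged), followed by iodinolysis of the aryllithium.

Step 3
Reactants: 5 1-(3,4-dihydroxyphenyl)ethan-1-one
Product: 6 1-[3,4-bis(methoxymethoxy)phenyl]ethan-1-one
Conditions: MOMCl, K2CO3, acetone, 0 °C to rt
Reagents that add atoms: chloromethyl methyl ether, COCCl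
Why: Phenol MOM etherification under carbonate, which leaves the methyl ketone untouched.

Step 4
Reactants: 6 1-[3,4-bis(methoxymethoxy)phenyl]ethan-1-one; 4 5-chloro-2-iodo-1,3-bis(methoxymethoxy)benzene
Product: 7 1-[3,4-bis(methoxymethoxy)phenyl]-2-[4-chloro-2,6-bis(methoxymethoxy)phenyl]ethan-1-one
Conditions: Pd2(dba)3, Xantphos, NaOt-Bu, toluene, 80 °C
Reagents that add atoms: none
Why: Palladium-catalysed ketone α-arylation (Buchwald–Hartwig enolate arylation), in which oxidative addition occurs at the C–I bond only (Xantphos does not activate the aryl chloride) and the crowded product resists a second arylation.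

Step 5
Reactants: 8 5-bromobenzene-1,3-diol
Product: 9 1-bromo-3,5-bis(methoxymethoxy)benzene
Conditions: MOMCl, K2CO3, acetone, 0 °C to rt
Reagents that add atoms: chloromethyl methyl ether, COCCl
Why: Phenol MOM etherification by Williamson-type O-alkylation.

Step 6
Reactants: 7 1-[3,4-bis(methoxymethoxy)phenyl]-2-[4-chloro-2,6-bis(methoxymethoxy)phenyl]ethan-1-one; 9 1-bromo-3,5-bis(methoxymethoxy)benzene
Product: 10 rac-1-[3,4-bis(methoxymethoxy)phenyl]-2-[3,5-bis(methoxymethoxy)phenyl]-2-[4-chloro-2,6-bis(methoxymethoxy)phenyl]ethan-1-one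
Conditions: Pd2(dba)3, Xantphos, NaOt-Bu, toluene, 90 °C
Reagents that add atoms: none
Why: Second palladium-catalysed α-arylation at the more acidic benzylic position with the unhindered aryl bromide (C–Br reacts, C–Cl is kept); the new methine forms racemic and stays base-labile, which the next step exploits.

Step 7
Reactants: 10 rac-1-[3,4-bis(methoxymethoxy)phenyl]-2-[3,5-bis(methoxymethoxy)phenyl]-2-[4-chloro-2,6-bis(methoxymethoxy)phenyl]ethan-1-one
Product: 11 (1S,2S)-1-[3,4-bis(methoxymethoxy)phenyl]-2-[3,5-bis(methoxymethoxy)phenyl]-2-[4-chloro-2,6-bis(methoxymethoxy)phenyl]ethan-1-ol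
Conditions: RuCl2[(R)-xylbinap][(R)-daipen] (1 mol%), t-BuOK (10 mol%), H2 (10 atm), i-PrOH/THF, 25 °C; chromatography
Reagents that add atoms: none
Why: Noyori asymmetric hydrogenation with dynamic kinetic resolution, in which base racemises the acidic α,α-diaryl ketone while the catalyst fixes the carbinol centre as S and reduces the Felkin–Anh epimer faster, so the diarylmethine centre emerges S; the minor diastereomer is removed by chromatography.

Step 8
Reactants: 11 (1S,2S)-1-[3,4-bis(methoxymethoxy)phenyl]-2-[3,5-bis(methoxymethoxy)phenyl]-2-[4-chloro-2,6-bis(methoxymethoxy)phenyl]ethan-1-ol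
Product: 14 (2S,3S)-6-chloro-2-(3,4-dihydroxyphenyl)-3-(3,5-dihydroxyphenyl)-2,3-dihydro-1-benzofuran-4-ol, via hexaphenol carbinol 12 (not isolated), via para-quinone methide 13 (not isolated)
Conditions: HCl (2 M), MeOH/THF, 45 °C, argon
Reagents that add atoms: none
Why: Acid removes the six MOM groups and ionises the 4-hydroxybenzylic alcohol to a para-quinone methide that is trapped by the flanking phenol in a 5-exo intramolecular oxa-Michael (1,6-conjugate) addition; the carbinol configuration is erased and C2 is set trans to the fixed C3 aryl under reversible, thermodynamic control, giving the (2S,3S) ring.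

Step 9
Reactants: 14 (2S,3S)-6-chloro-2-(3,4-dihydroxyphenyl)-3-(3,5-dihydroxyphenyl)-2,3-dihydro-1-benzofuran-4-ol
Product: 15 (2S,3S)-2-[3,4-bis(methoxymethoxy)phenyl]-3-[3,5-bis(methoxymethoxy)phenyl]-6-chloro-4-(methoxymethoxy)-2,3-dihydro-1-benzofuran
Conditions: MOMCl (excess), K2CO3, DMF, 0 to 40 °C
Reagents that add atoms: chloromethyl methyl ether, COCCl
Why: Exhaustive Williamson MOM etherification re-masks the five phenols so that the aryl chloride can enter the base-mediated coupling; no stereocentre is touched.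

Step 10
Reactants: 16 methyl 4-bromo-3,5-dihydroxybenzoate
Product: 17 methyl 4-bromo-3,5-bis(methoxymethoxy)benzoate
Conditions: MOMCl, K2CO3, acetone, 0 °C to rt
Reagents that add atoms: chloromethyl methyl ether, COCCl
Why: Phenol MOM etherification by Williamson-type O-alkylation; the ester is inert to carbonate.

Step 11
Reactants: 17 methyl 4-bromo-3,5-bis(methoxymethoxy)benzoate
Product: 18 [4-bromo-3,5-bis(methoxymethoxy)phenyl]methanol
Conditions: i-Bu2AlH, CH2Cl2, −78 to 0 °C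
Reagents that add atoms: none
Why: Hydride reduction of the ester to the benzylic alcohol, with the aryl bromide and MOM ethers inert to i-Bu2AlH.

Step 12
Reactants: 18 [4-bromo-3,5-bis(methoxymethoxy)phenyl]methanol
Product: 19 2-bromo-5-(bromomethyl)-1,3-bis(methoxymethoxy)benzene
Conditions: CBr4, PPh3, CH2Cl2, 0 °C
Reagents that add atoms: carbon tetrabromide, BrC(Br)(Br)Br
Why: Appel bromination converts the primary benzylic alcohol to the bromide under neutral conditions that spare the acid-sensitive MOM ethers.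

Step 13
Reactants: 19 2-bromo-5-(bromomethyl)-1,3-bis(methoxymethoxy)benzene
Product: 20 diethyl {[4-bromo-3,5-bis(methoxymethoxy)phenyl]methyl}phosphonate
Conditions: P(OEt)3 (neat), 130 °C
Reagents that add atoms: triethyl phosphite, CCOP(OCC)OCC
Why: Michaelis–Arbuzov reaction of the benzylic bromide; the aryl bromide does not react without a transition-metal catalyst.

Step 14
Reactants: 21 4-hydroxybenzaldehyde
Product: 22 4-(methoxymethoxy)benzaldehyde
Conditions: MOMCl, K2CO3, acetone, 0 °C to rt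
Reagents that add atoms: chloromethyl methyl ether, COCCl
Why: Phenol MOM etherification by Williamson-type O-alkylation.

Step 15
Reactants: 20 diethyl {[4-bromo-3,5-bis(methoxymethoxy)phenyl]methyl}phosphonate; 22 4-(methoxymethoxy)benzaldehyde
Product: 23 2-bromo-1,3-bis(methoxymethoxy)-5-[(E)-2-[4-(methoxymethoxy)phenyl]ethenyl]benzene
Conditions: KOt-Bu, THF, 0 °C to rt
Reagents that add atoms: none
Why: Horner–Wadsworth–Emmons olefination of a benzylic phosphonate with an aryl aldehyde gives the stilbene with high E selectivity.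

Step 16
Reactants: 24 1-(4-hydroxyphenyl)ethan-1-one
Product: 25 1-[4-(methoxymethoxy)phenyl]ethan-1-one
Conditions: MOMCl, K2CO3, acetone, 0 °C to rt
Reagents that add atoms: chloromethyl methyl ether, COCCl
Why: Phenol MOM etherification by Williamson-type O-alkylation.

Step 17
Reactants: 25 1-[4-(methoxymethoxy)phenyl]ethan-1-one; 23 2-bromo-1,3-bis(methoxymethoxy)-5-[(E)-2-[4-(methoxymethoxy)phenyl]ethenyl]benzene
Product: 26 2-{2,6-bis(methoxymethoxy)-4-[(E)-2-[4-(methoxymethoxy)phenyl]ethenyl]phenyl}-1-[4-(methoxymethoxy)phenyl]ethan-1-one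
Conditions: Pd2(dba)3, XPhos, NaOt-Bu, toluene, 90 °C
Reagents that add atoms: none
Why: Palladium-catalysed α-arylation of the methyl ketone enolate with the di-ortho-alkoxy aryl bromide, the bulky biaryl phosphine promoting oxidative addition and reductive elimination while the stilbene is a spectator.

Step 18
Reactants: 26 2-{2,6-bis(methoxymethoxy)-4-[(E)-2-[4-(methoxymethoxy)phenyl]ethenyl]phenyl}-1-[4-(methoxymethoxy)phenyl]ethan-1-one; 15 (2S,3S)-2-[3,4-bis(methoxymethoxy)phenyl]-3-[3,5-bis(methoxymethoxy)phenyl]-6-chloro-4-(methoxymethoxy)-2,3-dihydro-1-benzofuran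
Product: 27 (2RS)-2-{(2S,3S)-2-[3,4-bis(methoxymethoxy)phenyl]-3-[3,5-bis(methoxymethoxy)phenyl]-4-(methoxymethoxy)-2,3-dihydro-1-benzofuran-6-yl}-2-{2,6-bis(methoxymethoxy)-4-[(E)-2-[4-(methoxymethoxy)phenyl]ethenyl]phenyl}-1-[4-(methoxymethoxy)phenyl]ethan-1-one (both epimers at C2 of the ethanone)
Conditions: Pd2(dba)3, XPhos, K3PO4, toluene, 100 °C
Reagents that add atoms: none
Why: Convergent palladium-catalysed α-arylation of the benzylic ketone with the unhindered aryl chloride (XPhos activates C–Cl and the mild phosphate base spares the dihydrobenzofuran); the new methine forms as both epimers and remains epimerisable.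

Step 19
Reactants: 27 (2RS)-triaryl ketone from step 18
Product: 28 (1R,2R)-2-{(2S,3S)-2-[3,4-bis(methoxymethoxy)phenyl]-3-[3,5-bis(methoxymethoxy)phenyl]-4-(methoxymethoxy)-2,3-dihydro-1-benzofuran-6-yl}-2-{2,6-bis(methoxymethoxy)-4-[(E)-2-[4-(methoxymethoxy)phenyl]ethenyl]phenyl}-1-[4-(methoxymethoxy)phenyl]ethan-1-ol
Conditions: RuCl2[(S)-xylbinap][(S)-daipen] (1 mol%), t-BuOK (10 mol%), H2 (10 atm), i-PrOH/THF, 25 °C; chromatography
Reagents that add atoms: none
Why: Noyori dynamic kinetic asymmetric hydrogenation with the antipodal catalyst sets the carbinol as R by catalyst control and the diarylmethine as R through the faster-reacting Felkin–Anh epimer of the equilibrating ketone, the stilbene and ring B being inert; diastereomers are separated.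

Step 20
Reactants: 28 (1R,2R)-carbinol from step 19
Product: 31 (2R,3R)-3-[(2S,3S)-2-(3,4-dihydroxyphenyl)-3-(3,5-dihydroxyphenyl)-4-hydroxy-2,3-dihydro-1-benzofuran-6-yl]-2-(4-hydroxyphenyl)-6-[(E)-2-(4-hydroxyphenyl)ethenyl]-2,3-dihydro-1-benzofuran-4-ol, via nonaphenol carbinol 29 (not isolated), via para-quinone methide 30 (not isolated)
Conditions: HCl (2 M), MeOH/THF, 45 °C, argon, dark
Reagents that add atoms: none
Why: Acid strips the nine MOM groups, the 4-hydroxybenzylic alcohol collapses to a para-quinone methide and a flanking ring-A phenol closes the second dihydrobenzofuran by 5-exo intramolecular oxa-Michael (1,6-) addition, trans to the fixed C3 substituent under thermodynamic control, giving the (2R,3R) ring and the free octaphenol.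

**Compound list**
1 | 5-chlorobenzene-1,3-diol | Oc1cc(O)cc(Cl)c1 | starting material
2 | 1-chloro-3,5-bis(methoxymethoxy)benzene | COCOc1cc(Cl)cc(OCOC)c1 | intermediate
3 | [4-chloro-2,6-bis(methoxymethoxy)phenyl]lithium | [Li]c1c(OCOC)cc(Cl)cc1OCOC | intermediate
4 | 5-chloro-2-iodo-1,3-bis(methoxymethoxy)benzene | COCOc1cc(Cl)cc(OCOC)c1I | intermediate
5 | 1-(3,4-dihydroxyphenyl)ethan-1-one | CC(=O)c1ccc(O)c(O)c1 | starting material
6 | 1-[3,4-bis(methoxymethoxy)phenyl]ethan-1-one | CC(=O)c1ccc(OCOC)c(OCOC)c1 | intermediate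
7 | 1-[3,4-bis(methoxymethoxy)phenyl]-2-[4-chloro-2,6-bis(methoxymethoxy)phenyl]ethan-1-one | O=C(Cc1c(OCOC)cc(Cl)cc1OCOC)c1ccc(OCOC)c(OCOC)c1 | intermediate
8 | 5-bromobenzene-1,3-diol | Oc1cc(O)cc(Br)c1 | starting material
9 | 1-bromo-3,5-bis(methoxymethoxy)benzene | COCOc1cc(Br)cc(OCOC)c1 | intermediate
10 | rac-1-[3,4-bis(methoxymethoxy)phenyl]-2-[3,5-bis(methoxymethoxy)phenyl]-2-[4-chloro-2,6-bis(methoxymethoxy)phenyl]ethan-1-one | O=C(C(c1cc(OCOC)cc(OCOC)c1)c1c(OCOC)cc(Cl)cc1OCOC)c1ccc(OCOC)c(OCOC)c1 | intermediate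
11 | (1S,2S)-1-[3,4-bis(methoxymethoxy)phenyl]-2-[3,5-bis(methoxymethoxy)phenyl]-2-[4-chloro-2,6-bis(methoxymethoxy)phenyl]ethan-1-ol | O[C@H](c1ccc(OCOC)c(OCOC)c1)[C@H](c1c(OCOC)cc(Cl)cc1OCOC)c1cc(OCOC)cc(OCOC)c1 | intermediate
12 | (1S,2S)-2-(4-chloro-2,6-dihydroxyphenyl)-1-(3,4-dihydroxyphenyl)-2-(3,5-dihydroxyphenyl)ethan-1-ol | O[C@H](c1ccc(O)c(O)c1)[C@H](c1c(O)cc(Cl)cc1O)c1cc(O)cc(O)c1 | intermediate
13 | 4-[(2S)-2-(4-chloro-2,6-dihydroxyphenyl)-2-(3,5-dihydroxyphenyl)ethylidene]-2-hydroxycyclohexa-2,5-dien-1-one | O=C1C=CC(=C[C@H](c2c(O)cc(Cl)cc2O)c2cc(O)cc(O)c2)C=C1O | intermediate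
14 | (2S,3S)-6-chloro-2-(3,4-dihydroxyphenyl)-3-(3,5-dihydroxyphenyl)-2,3-dihydro-1-benzofuran-4-ol | Clc1cc(O)c2c(c1)O[C@H](c1ccc(O)c(O)c1)[C@H]2c1cc(O)cc(O)c1 | intermediate
15 | (2S,3S)-2-[3,4-bis(methoxymethoxy)phenyl]-3-[3,5-bis(methoxymethoxy)phenyl]-6-chloro-4-(methoxymethoxy)-2,3-dihydro-1-benzofuran | Clc1cc(OCOC)c2c(c1)O[C@H](c1ccc(OCOC)c(OCOC)c1)[C@H]2c1cc(OCOC)cc(OCOC)c1 | intermediate
16 | methyl 4-bromo-3,5-dihydroxybenzoate | COC(=O)c1cc(O)c(Br)c(O)c1 | starting material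
17 | methyl 4-bromo-3,5-bis(methoxymethoxy)benzoate | COC(=O)c1cc(OCOC)c(Br)c(OCOC)c1 | intermediate
18 | [4-bromo-3,5-bis(methoxymethoxy)phenyl]methanol | OCc1cc(OCOC)c(Br)c(OCOC)c1 | intermediate
19 | 2-bromo-5-(bromomethyl)-1,3-bis(methoxymethoxy)benzene | BrCc1cc(OCOC)c(Br)c(OCOC)c1 | intermediate
20 | diethyl {[4-bromo-3,5-bis(methoxymethoxy)phenyl]methyl}phosphonate | CCOP(=O)(OCC)Cc1cc(OCOC)c(Br)c(OCOC)c1 | intermediate
21 | 4-hydroxybenzaldehyde | O=Cc1ccc(O)cc1 | starting material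
22 | 4-(methoxymethoxy)benzaldehyde | COCOc1ccc(C=O)cc1 | intermediate
23 | 2-bromo-1,3-bis(methoxymethoxy)-5-[(E)-2-[4-(methoxymethoxy)phenyl]ethenyl]benzene | COCOc1ccc(/C=C/c2cc(OCOC)c(Br)c(OCOC)c2)cc1 | intermediate
24 | 1-(4-hydroxyphenyl)ethan-1-one | CC(=O)c1ccc(O)cc1 | starting material
25 | 1-[4-(methoxymethoxy)phenyl]ethan-1-one | CC(=O)c1ccc(OCOC)cc1 | intermediate
26 | 2-{2,6-bis(methoxymethoxy)-4-[(E)-2-[4-(methoxymethoxy)phenyl]ethenyl]phenyl}-1-[4-(methoxymethoxy)phenyl]ethan-1-one | O=C(Cc1c(OCOC)cc(/C=C/c2ccc(OCOC)cc2)cc1OCOC)c1ccc(OCOC)cc1 | intermediate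
27 | (2RS)-2-{(2S,3S)-2-[3,4-bis(methoxymethoxy)phenyl]-3-[3,5-bis(methoxymethoxy)phenyl]-4-(methoxymethoxy)-2,3-dihydro-1-benzofuran-6-yl}-2-{2,6-bis(methoxymethoxy)-4-[(E)-2-[4-(methoxymethoxy)phenyl]ethenyl]phenyl}-1-[4-(methoxymethoxy)phenyl]ethan-1-one | O=C(C(c1cc(OCOC)c2c(c1)O[C@H](c1ccc(OCOC)c(OCOC)c1)[C@H]2c1cc(OCOC)cc(OCOC)c1)c1c(OCOC)cc(/C=C/c2ccc(OCOC)cc2)cc1OCOC)c1ccc(OCOC)cc1 | intermediate
28 | (1R,2R)-2-{(2S,3S)-2-[3,4-bis(methoxymethoxy)phenyl]-3-[3,5-bis(methoxymethoxy)phenyl]-4-(methoxymethoxy)-2,3-dihydro-1-benzofuran-6-yl}-2-{2,6-bis(methoxymethoxy)-4-[(E)-2-[4-(methoxymethoxy)phenyl]ethenyl]phenyl}-1-[4-(methoxymethoxy)phenyl]ethan-1-ol | O[C@@H](c1ccc(OCOC)cc1)[C@@H](c1c(OCOC)cc(/C=C/c2ccc(OCOC)cc2)cc1OCOC)c1cc(OCOC)c2c(c1)O[C@H](c1ccc(OCOC)c(OCOC)c1)[C@H]2c1cc(OCOC)cc(OCOC)c1 | intermediate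
29 | (1R,2R)-2-[(2S,3S)-2-(3,4-dihydroxyphenyl)-3-(3,5-dihydroxyphenyl)-4-hydroxy-2,3-dihydro-1-benzofuran-6-yl]-2-{2,6-dihydroxy-4-[(E)-2-(4-hydroxyphenyl)ethenyl]phenyl}-1-(4-hydroxyphenyl)ethan-1-ol | O[C@@H](c1ccc(O)cc1)[C@@H](c1c(O)cc(/C=C/c2ccc(O)cc2)cc1O)c1cc(O)c2c(c1)O[C@H](c1ccc(O)c(O)c1)[C@H]2c1cc(O)cc(O)c1 | intermediate
30 | 4-[(2R)-2-[(2S,3S)-2-(3,4-dihydroxyphenyl)-3-(3,5-dihydroxyphenyl)-4-hydroxy-2,3-dihydro-1-benzofuran-6-yl]-2-{2,6-dihydroxy-4-[(E)-2-(4-hydroxyphenyl)ethenyl]phenyl}ethylidene]cyclohexa-2,5-dien-1-one | O=C1C=CC(=C[C@@H](c2c(O)cc(/C=C/c3ccc(O)cc3)cc2O)c2cc(O)c3c(c2)O[C@H](c2ccc(O)c(O)c2)[C@H]3c2cc(O)cc(O)c2)C=C1 | intermediate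
31 | (2R,3R)-3-[(2S,3S)-2-(3,4-dihydroxyphenyl)-3-(3,5-dihydroxyphenyl)-4-hydroxy-2,3-dihydro-1-benzofuran-6-yl]-2-(4-hydroxyphenyl)-6-[(E)-2-(4-hydroxyphenyl)ethenyl]-2,3-dihydro-1-benzofuran-4-ol | Oc1ccc(/C=C/c2cc(O)c3c(c2)O[C@@H](c2ccc(O)cc2)[C@@H]3c2cc(O)c3c(c2)O[C@H](c2ccc(O)c(O)c2)[C@H]3c2cc(O)cc(O)c2)cc1 | target

**Totals**
Total step count: 20.
Longest linear sequence: 10 steps (steps 1, 2, 4, 6, 7, 8, 9, 18, 19, 20); the ring-A branch (steps 10–13, 15, 17, then 18–20) is 9 steps.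

**Steps most likely to fail, with fallbacks**

Step 7, the dynamic kinetic hydrogenation of the hindered, electron-rich triaryl ketone, may be slow or give poor diastereoselection. The fallback sets out from 10 and replaces the dynamic process by reagent-controlled reduction with recycling. Me-CBS oxazaborolidine (enantiomer chosen to give 11) with BH3·SMe2 (THF, −20 °C) reduces both ketone enantiomers to (1S)-carbinols, namely 11 and its epimer (1S,2R)-1-[3,4-bis(methoxymethoxy)phenyl]-2-[3,5-bis(methoxymethoxy)phenyl]-2-[4-chloro-2,6-bis(methoxymethoxy)phenyl]ethan-1-ol F1. Chromatography returns 11 to the route. F1 is oxidised with Dess–Martin periodinane back to ketone 10, whose methine re-equilibrates, for another pass.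

Step 18, the union, forms a triaryl-substituted carbon from an enolate that already carries the di-ortho-substituted aryl and may stall. The fallback sets out from 25 and 15 and reverses the order of the two C–C bond formations. The unhindered chloride 15 is first coupled with methyl ketone 25 (Pd2(dba)3, XPhos, K3PO4, toluene, 100 °C) to give 2-{(2S,3S)-2-[3,4-bis(methoxymethoxy)phenyl]-3-[3,5-bis(methoxymethoxy)phenyl]-4-(methoxymethoxy)-2,3-dihydro-1-benzofuran-6-yl}-1-[4-(methoxymethoxy)phenyl]ethan-1-one F2. F2 is then arylated with bromostilbene 23 under the same catalyst, so the hindered aryl sits on palladium and not on the enolate carbon. This comes back to the route at 27.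

Step 4, the α-arylation with a di-ortho-alkoxy aryl iodide that also carries a chloride, may suffer from slow oxidative addition or loss of chemoselectivity. The fallback sets out from 2 (through aryllithium 3) and from 6 and inverts the polarity of the coupling. Aryllithium 3 is quenched with B(OMe)3 and aqueous NH4Cl to give [4-chloro-2,6-bis(methoxymethoxy)phenyl]boronic acid F3. Ketone 6 is brominated (PhNMe3Br3, THF, 0 °C) to 2-bromo-1-[3,4-bis(methoxymethoxy)phenyl]ethan-1-one F4. Suzuki-type coupling of F3 with F4 (Pd(PPh3)4, K3PO4, toluene/water, 60 °C) comes back to the route at 7.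

**Further compounds**
F1 | step 7 | (1S,2R)-1-[3,4-bis(methoxymethoxy)phenyl]-2-[3,5-bis(methoxymethoxy)phenyl]-2-[4-chloro-2,6-bis(methoxymethoxy)phenyl]ethan-1-ol | O[C@H](c1ccc(OCOC)c(OCOC)c1)[C@@H](c1c(OCOC)cc(Cl)cc1OCOC)c1cc(OCOC)cc(OCOC)c1
F2 | step 18 | 2-{(2S,3S)-2-[3,4-bis(methoxymethoxy)phenyl]-3-[3,5-bis(methoxymethoxy)phenyl]-4-(methoxymethoxy)-2,3-dihydro-1-benzofuran-6-yl}-1-[4-(methoxymethoxy)phenyl]ethan-1-one | O=C(Cc1cc(OCOC)c2c(c1)O[C@H](c1ccc(OCOC)c(OCOC)c1)[C@H]2c1cc(OCOC)cc(OCOC)c1)c1ccc(OCOC)cc1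
F3 | step 4 | [4-chloro-2,6-bis(methoxymethoxy)phenyl]boronic acid | OB(O)c1c(OCOC)cc(Cl)cc1OCOC
F4 | step 4 | 2-bromo-1-[3,4-bis(methoxymethoxy)phenyl]ethan-1-one | O=C(CBr)c1ccc(OCOC)c(OCOC)c1
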